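The numbers in the tables were generated by integration from invented constants; the scatter is artificial.

I counted amounts first. Z was charged at 0.20 M in the new flasks and J not at all, but the held Q feeds J towards 73 mM. So I took cJ as constant and Z as the limiting reagent. The balance of Z then makes G's gain pseudo-first-order: G grows as k' times cZ, and I counted the other steps as a drain on Z.

| setting | winter | dawn | Wednesday's | Thursday's | Sunday's |
|---|---|---|---|---|---|
| Z | 0.13 M | 0.30 M | 0.20 M | 0.20 M | 0.20 M |
| Q | 73 mM (held) | 73 mM (held) | 73 mM (held) | 73 mM (held) | 73 mM (held) |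
| temperature | −40 °C | −5 °C | 25 °C | −5 °C | −35 °C |
| remark | run made earlier | run made earlier |  |  |  |
| time |  |  | 15 h | 15 h | 15 h |

| run | time / h | G / % |
|---|---|---|
| winter | 30.0 | 5 |
| winter | 60.0 | 4 |
| winter | 120 | 12 |
| winter | 240 | 21 |
| winter | 480 | 34 |
| dawn | 20.0 | 32 |
| dawn | 40.0 | 34 |
| dawn | 72.0 | 38 |
| dawn | 96.0 | 35 |

(scatter of a reading: 2 percentage points)

* which flask leads in amount of G, in percent of the Z charged ("all alike" within 1.5 percentage points) (Wednesday's / Thursday's / Sunday's / all alike)
* how much G is there at the end, in percent of the Z charged: Wednesday's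
* how much G is there at the end, in percent of the Z charged: Thursday's
* how much G is there at the end, in percent of the Z charged: Sunday's

- a species is counted by the Z in it: one X counts as two
- at the start none of J is dissolved
- candidate steps: Z + J -> G; Z -> E; 2 Z -> X; G <-> L; Q <-> J

In the dawn run the last three readings averaged 35.7 %, which I read as a plateau, each reading carrying a scatter of 2 percentage points. If Z dies away exponentially at a rate λ, G approaches that plateau as 1 − exp(−λt), so the reading at 20.0 h gave λ = 0.114 h⁻¹. The product of plateau and λ, 0.0406 h⁻¹, is my reading of k' at −5 °C: the share of the Z present that becomes G per hour.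

In the winter run I took Z as near its charge early on, so the single reading at 120 h gave a rough k' of 0.00100 h⁻¹. I interpolated ln k' straight in temperature between the two runs and got 0.00170 h⁻¹ at −35 °C. Taking Z as near its charge again, I expected about 2.55 % of G in Sunday's flask. I carried plateau and λ over from the dawn run, although that run began at 0.30 M of Z and Thursday's flask at 0.20 M, and they gave Thursday's flask 29.2 %. Wednesday's flask lay outside my two temperatures, so I reckoned nothing for it.

The forecast named Thursday's as leader, with 14 % for Wednesday's, 36 % for Thursday's and 3.5 % for Sunday's, and it said “Thursday sits near the plateau”. My figures for Thursday's and Sunday's were lower than its figures.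

The simulation gave 16.0 % for Wednesday's, 32.6 % for Thursday's and 2.96 % for Sunday's, so Thursday's led.

    Z + J → G (k = 6.81 M⁻¹ h⁻¹, Ea = 54.0 kJ mol⁻¹)
    Z → E (k = 1.20 h⁻¹, Ea = 84.0 kJ mol⁻¹)
    2 Z → X (k = 1.19 M⁻¹ h⁻¹, Ea = 52.0 kJ mol⁻¹)
    G ⇌ L (K = 0.390, k = 0.185 h⁻¹, Ea = 101 kJ mol⁻¹, ΔH = 7.00 kJ mol⁻¹)
    Q ⇌ J, rate k5*(csat - [J]) (kL = 11.5 h⁻¹)
    (constants at 25 °C)

Thursday's flask had converted 75.4 % of its Z by the end. Its Z stood at 46.8 % after 7.50 h and 24.6 % after 15.0 h, a trapezoid mean of 54.5 %. My 0.0406 h⁻¹ on that mean over 15 h gave 33.2 % of G, beside the 32.6 % computed.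

A neighbour flask, Sunday's recipe at −10 °C, took k' = 0.0239 h⁻¹ from the same interpolation. With Z ending at 41.0 %, the mean of charge and end, 70.5 %, gave 25.3 % of G. The computed flask holds 26.2 %.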